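The butenolide (ring C) is cut open to a cis 4-oxo-2-enoate, and its γ-carbon C5, the ketone-level carbon lying between the exocyclic =CH beside the methyl-bearing stereocentre and ring C4–H, is supplied as carbon monoxide. A single palladium-catalysed carbonylative Negishi coupling joins a primary alkylzinc iodide, CO and a (Z)-β-iodoacrylate, making both C–C bonds at C5 without closing a ring. The zinc partner comes from the (S)-primary iodide that already carries the E,E-diene and the two furans (rings A and B); the other partner is methyl (Z)-3-iodo-2-(silyloxymethyl)acrylate. Saponification, dehydration and desilylation then deliver the Z-alkylidene butenolide.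

Key step: step 12

Assumption: ring A is the terminal furan-3-yl ring, ring B the 3,4-disubstituted furan and ring C the butenolide; the target is read as S at the methyl-bearing carbon, Z at the exocyclic alkene and E,E in the diene. The carbinol carbon of 4 and the lactol carbon of 28 are formed without control because each is removed one step later.

Step 1
Reactants: 1 3,4-dibromofuran; 2 furan-3-carbaldehyde
Product: 4 (4-bromofuran-3-yl)(furan-3-yl)methanol, via (4-bromofuran-3-yl)lithium 3 (not isolated)
Conditions: n-BuLi (1.0 equiv), Et2O, −78 °C; then 2, −78 °C; H2O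
Reagents that add atoms: none
Why: Bromine–lithium exchange at one of the two equivalent C–Br bonds of 1 is much faster than ring deprotonation at −78 °C and the 3-furyllithium adds 1,2 to the aldehyde (organolithium carbonyl addition); the carbinol centre forms as a racemate and is removed in step 2.

Step 2
Reactants: 4 (4-bromofuran-3-yl)(furan-3-yl)methanol
Product: 5 3-bromo-4-(furan-3-ylmethyl)furan
Conditions: Et3SiH (3 equiv), CF3CO2H (2 equiv), CH2Cl2, −20 → 0 °C
Reagents that add atoms: none
Why: Ionic hydrogenation: acid ionises the doubly furyl-stabilised carbinol and Et3SiH, present in excess in cold dilute solution, should reduce the cation faster than it can attack another furan, while the ring C–Br bond is inert.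

Step 3
Reactants: 5 3-bromo-4-(furan-3-ylmethyl)furan; 6 oxetane
Product: 8 3-[4-(furan-3-ylmethyl)furan-3-yl]propan-1-ol, via [4-(furan-3-ylmethyl)furan-3-yl]lithium 7 (not isolated)
Conditions: n-BuLi (1.05 equiv), THF, −78 °C; then 6, BF3·OEt2, −78 °C; H2O
Reagents that add atoms: none
Why: Bromine–lithium exchange gives the ring B 3-furyllithium, which opens BF3-activated oxetane by SN2 attack at a CH2 group (Lewis acid-assisted cyclic ether opening by an organolithium), and −78 °C throughout suppresses lithium migration to the α-positions.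

Step 4
Reactants: 8 3-[4-(furan-3-ylmethyl)furan-3-yl]propan-1-ol
Product: 9 3-[4-(furan-3-ylmethyl)furan-3-yl]propanal
Conditions: Dess–Martin periodinane, CH2Cl2, 0 °C → rt
Reagents that add atoms: none
Why: Dess–Martin oxidation of a primary alcohol stops at the aldehyde under near-neutral conditions that should leave both furans untouched.

Step 5
Reactants: 9 3-[4-(furan-3-ylmethyl)furan-3-yl]propanal; 10 2-(triphenyl-λ5-phosphanylidene)propanal
Product: 11 (2E)-5-[4-(furan-3-ylmethyl)furan-3-yl]-2-methylpent-2-enal
Conditions: toluene, 80 °C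
Reagents that add atoms: none
Why: Wittig olefination with the formyl-stabilised ylide should give the E trisubstituted enal under thermodynamic control, and the saturated aldehyde 9 reacts much faster than the conjugated α-branched product, so over-homologation should be minor.

Step 6
Reactants: 11 (2E)-5-[4-(furan-3-ylmethyl)furan-3-yl]-2-methylpent-2-enal; 12 iodoform
Product: 13 3-(furan-3-ylmethyl)-4-[(3E,5E)-6-iodo-4-methylhexa-3,5-dien-1-yl]furan
Conditions: CrCl2 (6 equiv), 12 (2 equiv), THF, 0 °C → rt, dark
Reagents that add atoms: none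
Why: Takai olefination: the geminal dichromium reagent formed from iodoform and CrCl2 adds to the aldehyde and anti elimination of the β-oxido organochromium should give the E vinyl iodide without touching the existing trisubstituted alkene or the furans.

Step 7
Reactants: 14 methyl (2R)-3-bromo-2-methylpropanoate; 13 3-(furan-3-ylmethyl)-4-[(3E,5E)-6-iodo-4-methylhexa-3,5-dien-1-yl]furan
Product: 16 methyl (2S,4E,6E)-9-[4-(furan-3-ylmethyl)furan-3-yl]-2,6-dimethylnona-4,6-dienoate, via bromo[(2R)-3-methoxy-2-methyl-3-oxopropyl]zinc 15 (not isolated)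
Conditions: 14 (1.5 equiv), Zn dust (BrCH2CH2Br/Me3SiCl-activated), LiCl, THF, 50 °C; supernatant added to 13, Pd(PPh3)4 (5 mol %), THF, rt → 40 °C
Reagents that add atoms: none
Why: Negishi sp3–sp2 coupling: zinc inserts into the primary C–Br bond, the alkylzinc transfers to the alkenylpalladium iodide formed from 13 with retention of the E geometry, and the stereocentre is a spectator because no bond to it is made or broken and the reagent is too weakly basic to enolise the ester (its descriptor changes from R to S only through the change in substituent priorities).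

Step 8
Reactants: 16 methyl (2S,4E,6E)-9-[4-(furan-3-ylmethyl)furan-3-yl]-2,6-dimethylnona-4,6-dienoate
Product: 17 (2S,4E,6E)-9-[4-(furan-3-ylmethyl)furan-3-yl]-2,6-dimethylnona-4,6-dien-1-ol
Conditions: LiAlH4, Et2O, 0 °C; aqueous work-up
Reagents that add atoms: none
Why: LiAlH4 reduction of the ester to the primary alcohol is fast at 0 °C, leaves the diene and the furans alone and should not epimerise the α-centre.

Step 9
Reactants: 17 (2S,4E,6E)-9-[4-(furan-3-ylmethyl)furan-3-yl]-2,6-dimethylnona-4,6-dien-1-ol
Product: 18 3-(furan-3-ylmethyl)-4-[(3E,5E,8S)-9-iodo-4,8-dimethylnona-3,5-dien-1-yl]furan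
Conditions: PPh3, I2, imidazole (premixed), CH2Cl2, 0 °C → rt, dark
Reagents that add atoms: iodine, II
Why: Appel-type iodination: the alcohol is activated as its alkoxyphosphonium ion and displaced by iodide in an SN2 step at the primary carbon, one atom away from the stereocentre, and premixing PPh3 and I2 keeps free iodine away from the diene and the furans.

Step 10
Reactants: 19 methyl propiolate; 20 formaldehyde
Product: 22 methyl (2Z)-2-(hydroxymethyl)-3-iodoprop-2-enoate, via magnesium iodoallenolate 21 (not isolated)
Conditions: MgI2 (1.2 equiv), CH2Cl2, 0 °C → rt, gaseous 20 from cracked paraformaldehyde; H2O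
Reagents that add atoms: magnesium diiodide, [Mg+2].[I-].[I-]
Why: Halo-aldol reaction (iodide-triggered Morita–Baylis–Hillman type): iodide adds to the MgI2-activated ynoate and the β-iodo allenolate is hydroxymethylated at the α-carbon from the side away from iodine, which should place iodine cis to the ester (Z).

Step 11
Reactants: 22 methyl (2Z)-2-(hydroxymethyl)-3-iodoprop-2-enoate
Product: 23 methyl (2Z)-2-{[(tert-butyldimethylsilyl)oxy]methyl}-3-iodoprop-2-enoate
Conditions: TBSCl, imidazole, CH2Cl2, 0 °C → rt
Reagents that add atoms: tert-butyldimethylsilyl chloride, CC(C)(C)[Si](C)(C)Cl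
Why: Standard silylation of a primary alcohol; the silyl ether masks the hydroxymethyl group through the organozinc, hydroxide and sulfonyl chloride steps and does not affect the alkene geometry.

Step 12
Reactants: 18 3-(furan-3-ylmethyl)-4-[(3E,5E,8S)-9-iodo-4,8-dimethylnona-3,5-dien-1-yl]furan; 24 carbon monoxide; 23 methyl (2Z)-2-{[(tert-butyldimethylsilyl)oxy]methyl}-3-iodoprop-2-enoate
Product: 26 methyl (2Z,6S,8E,10E)-2-{[(tert-butyldimethylsilyl)oxy]methyl}-13-[4-(furan-3-ylmethyl)furan-3-yl]-6,10-dimethyl-4-oxotrideca-2,8,10-trienoate, via alkylzinc iodide 25 (not isolated)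
Conditions: 18, Zn dust (BrCH2CH2Br/Me3SiCl-activated), LiCl, THF, 30 °C; supernatant added over 3 h to 23 (1.3 equiv), Pd(PPh3)4 (5 mol %), CO (1 atm), THF, rt
Reagents that add atoms: none
Why: Zerovalent palladium adds to the vinylic C–I bond of 23 with retention, CO inserts to give an acylpalladium iodide, the alkyl group of 25 is transferred from zinc, and reductive elimination releases ketone 26 with both C–C bonds to the new carbonyl carbon formed. The closest known reaction type is the three-component carbonylative Negishi ketone synthesis from alkylzinc iodides, CO (1 atm) and aryl or alkenyl iodides with Pd(PPh3)4. No ring closes and no stereocentre is created; the methyl-bearing centre sits β to zinc and afterwards β to the ketone, so it is not at risk. CO insertion must come before transmetalation, and a CO-saturated solution, slow addition of 25 (low standing concentration of the zinc reagent) and room temperature favour the acyl pathway over direct alkyl–alkenyl coupling. The Z geometry of 23 must also survive, which is expected because oxidative addition and acyl transfer are stereoretentive and the ester held cis to palladium can chelate the acyl complex. Excess zinc metal is removed beforehand so that it cannot insert into the activated C–I bond of 23.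

Step 13
Reactants: 26 methyl (2Z,6S,8E,10E)-2-{[(tert-butyldimethylsilyl)oxy]methyl}-13-[4-(furan-3-ylmethyl)furan-3-yl]-6,10-dimethyl-4-oxotrideca-2,8,10-trienoate
Product: 28 3-{[(tert-butyldimethylsilyl)oxy]methyl}-5-{(2S,4E,6E)-9-[4-(furan-3-ylmethyl)furan-3-yl]-2,6-dimethylnona-4,6-dien-1-yl}-5-hydroxyfuran-2(5H)-one, via lithium keto carboxylate 27 (not isolated)
Conditions: LiOH (1.5 equiv), THF/H2O, 0 °C; then 0.5 M HCl to pH 4, 0 °C
Reagents that add atoms: lithium hydroxide, [Li+].[OH-]
Why: Saponification of the methyl ester, assisted by the cis ketone, followed by mild acidification should give the keto acid in its ring form, the γ-hydroxybutenolide (addition of the carboxyl OH to the ketone), whose lactol carbon forms as both epimers and is flattened in step 14, while the methyl-bearing centre, β to the ketone, cannot enolise.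

Step 14
Reactants: 28 3-{[(tert-butyldimethylsilyl)oxy]methyl}-5-{(2S,4E,6E)-9-[4-(furan-3-ylmethyl)furan-3-yl]-2,6-dimethylnona-4,6-dien-1-yl}-5-hydroxyfuran-2(5H)-one
Product: 30 (5Z)-3-{[(tert-butyldimethylsilyl)oxy]methyl}-5-{(2S,4E,6E)-9-[4-(furan-3-ylmethyl)furan-3-yl]-2,6-dimethylnona-4,6-dien-1-ylidene}furan-2(5H)-one, via lactol mesylate 29 (not isolated)
Conditions: MsCl (1.5 equiv), Et3N (4 equiv), CH2Cl2, −40 → 0 °C
Reagents that add atoms: none
Why: Dehydration by sulfonylation and E1-type elimination: the lactol mesylate ionises to an acyloxy-stabilised cation that loses a proton from the only adjacent sp3 position, the side-chain CH2, and the Z alkene should dominate because it places the chain next to the ring oxygen and not next to C4–H; the cold amine base is too weak to deprotonate the newly allylic stereocentre.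

Step 15
Reactants: 30 (5Z)-3-{[(tert-butyldimethylsilyl)oxy]methyl}-5-{(2S,4E,6E)-9-[4-(furan-3-ylmethyl)furan-3-yl]-2,6-dimethylnona-4,6-dien-1-ylidene}furan-2(5H)-one
Product: 31 (5Z)-5-{(2S,4E,6E)-9-[4-(furan-3-ylmethyl)furan-3-yl]-2,6-dimethylnona-4,6-dien-1-ylidene}-3-(hydroxymethyl)furan-2(5H)-one
Conditions: HF·pyridine, pyridine, THF, 0 °C → rt
Reagents that add atoms: none
Why: Fluoride-induced Si–O cleavage (desilylation) under pyridine-buffered conditions should free the primary alcohol without opening the enol lactone, isomerising the exocyclic alkene or epimerising the allylic centre, as basic fluoride sources might.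

Compound list

1 | 3,4-dibromofuran | Brc1cocc1Br | starting material
2 | furan-3-carbaldehyde | O=Cc1ccoc1 | starting material
3 | (4-bromofuran-3-yl)lithium | [Li]c1cocc1Br | intermediate (not isolated)
4 | (4-bromofuran-3-yl)(furan-3-yl)methanol (racemic) | OC(c1cocc1Br)c1ccoc1 | intermediate
5 | 3-bromo-4-(furan-3-ylmethyl)furan | Brc1cocc1Cc1ccoc1 | intermediate
6 | oxetane | C1COC1 | starting material
7 | [4-(furan-3-ylmethyl)furan-3-yl]lithium | [Li]c1cocc1Cc1ccoc1 | intermediate (not isolated)
8 | 3-[4-(furan-3-ylmethyl)furan-3-yl]propan-1-ol | OCCCc1cocc1Cc1ccoc1 | intermediate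
9 | 3-[4-(furan-3-ylmethyl)furan-3-yl]propanal | O=CCCc1cocc1Cc1ccoc1 | intermediate
10 | 2-(triphenyl-λ5-phosphanylidene)propanal | CC(C=O)=P(c1ccccc1)(c1ccccc1)c1ccccc1 | starting material
11 | (2E)-5-[4-(furan-3-ylmethyl)furan-3-yl]-2-methylpent-2-enal | O=C/C(C)=C/CCc1cocc1Cc1ccoc1 | intermediate
12 | iodoform | IC(I)I | starting material
13 | 3-(furan-3-ylmethyl)-4-[(3E,5E)-6-iodo-4-methylhexa-3,5-dien-1-yl]furan | I/C=C/C(C)=C/CCc1cocc1Cc1ccoc1 | intermediate
14 | methyl (2R)-3-bromo-2-methylpropanoate | COC(=O)[C@@H](C)CBr | starting material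
15 | bromo[(2R)-3-methoxy-2-methyl-3-oxopropyl]zinc | COC(=O)[C@@H](C)C[Zn]Br | intermediate (not isolated)
16 | methyl (2S,4E,6E)-9-[4-(furan-3-ylmethyl)furan-3-yl]-2,6-dimethylnona-4,6-dienoate | COC(=O)[C@@H](C)C/C=C/C(C)=C/CCc1cocc1Cc1ccoc1 | intermediate
17 | (2S,4E,6E)-9-[4-(furan-3-ylmethyl)furan-3-yl]-2,6-dimethylnona-4,6-dien-1-ol | OC[C@@H](C)C/C=C/C(C)=C/CCc1cocc1Cc1ccoc1 | intermediate
18 | 3-(furan-3-ylmethyl)-4-[(3E,5E,8S)-9-iodo-4,8-dimethylnona-3,5-dien-1-yl]furan | IC[C@@H](C)C/C=C/C(C)=C/CCc1cocc1Cc1ccoc1 | intermediate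
19 | methyl propiolate | C#CC(=O)OC | starting material
20 | formaldehyde (from paraformaldehyde) | C=O | starting material
21 | iodomagnesium 3-iodo-1-methoxypropa-1,2-dien-1-olate | COC(O[Mg]I)=C=CI | intermediate (not isolated)
22 | methyl (2Z)-2-(hydroxymethyl)-3-iodoprop-2-enoate | COC(=O)/C(CO)=C\I | intermediate
23 | methyl (2Z)-2-{[(tert-butyldimethylsilyl)oxy]methyl}-3-iodoprop-2-enoate | COC(=O)/C(CO[Si](C)(C)C(C)(C)C)=C\I | intermediate
24 | carbon monoxide | [C-]#[O+] | starting material
25 | {(2S,4E,6E)-9-[4-(furan-3-ylmethyl)furan-3-yl]-2,6-dimethylnona-4,6-dien-1-yl}(iodo)zinc | I[Zn]C[C@@H](C)C/C=C/C(C)=C/CCc1cocc1Cc1ccoc1 | intermediate (not isolated)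
26 | methyl (2Z,6S,8E,10E)-2-{[(tert-butyldimethylsilyl)oxy]methyl}-13-[4-(furan-3-ylmethyl)furan-3-yl]-6,10-dimethyl-4-oxotrideca-2,8,10-trienoate | COC(=O)/C(CO[Si](C)(C)C(C)(C)C)=C\C(=O)C[C@@H](C)C/C=C/C(C)=C/CCc1cocc1Cc1ccoc1 | intermediate
27 | lithium (2Z,6S,8E,10E)-2-{[(tert-butyldimethylsilyl)oxy]methyl}-13-[4-(furan-3-ylmethyl)furan-3-yl]-6,10-dimethyl-4-oxotrideca-2,8,10-trienoate | [Li+].[O-]C(=O)/C(CO[Si](C)(C)C(C)(C)C)=C\C(=O)C[C@@H](C)C/C=C/C(C)=C/CCc1cocc1Cc1ccoc1 | intermediate (not isolated)
28 | 3-{[(tert-butyldimethylsilyl)oxy]methyl}-5-{(2S,4E,6E)-9-[4-(furan-3-ylmethyl)furan-3-yl]-2,6-dimethylnona-4,6-dien-1-yl}-5-hydroxyfuran-2(5H)-one (both epimers at the lactol carbon) | O=C1OC(O)(C[C@@H](C)C/C=C/C(C)=C/CCc2cocc2Cc2ccoc2)C=C1CO[Si](C)(C)C(C)(C)C | intermediate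
29 | 4-{[(tert-butyldimethylsilyl)oxy]methyl}-2-{(2S,4E,6E)-9-[4-(furan-3-ylmethyl)furan-3-yl]-2,6-dimethylnona-4,6-dien-1-yl}-5-oxo-2,5-dihydrofuran-2-yl methanesulfonate | CS(=O)(=O)OC1(C[C@@H](C)C/C=C/C(C)=C/CCc2cocc2Cc2ccoc2)OC(=O)C(CO[Si](C)(C)C(C)(C)C)=C1 | intermediate (not isolated)
30 | (5Z)-3-{[(tert-butyldimethylsilyl)oxy]methyl}-5-{(2S,4E,6E)-9-[4-(furan-3-ylmethyl)furan-3-yl]-2,6-dimethylnona-4,6-dien-1-ylidene}furan-2(5H)-one | CC(/C=C/C[C@H](C)/C=C1/C=C(CO[Si](C)(C)C(C)(C)C)C(=O)O1)=C\CCc1cocc1Cc1ccoc1 | intermediate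
31 | (5Z)-5-{(2S,4E,6E)-9-[4-(furan-3-ylmethyl)furan-3-yl]-2,6-dimethylnona-4,6-dien-1-ylidene}-3-(hydroxymethyl)furan-2(5H)-one | CC(/C=C/C[C@H](C)/C=C1/C=C(CO)C(=O)O1)=C\CCc1cocc1Cc1ccoc1 | target

Total step count: 15. Longest linear sequence: 13 steps (steps 1–9 and 12–15); steps 10–11 form the short branch to 23.

Steps most likely to fail

1. Step 12. Transmetalation from zinc may overtake CO insertion at the electron-poor alkenylpalladium, so that the alkyl group couples directly without the carbonyl carbon. The cis enoate may also isomerise under palladium and phosphine, after which the keto ester could no longer lactonise. The fallback sets out from 17 and 22 and returns at 31. Alcohol 17 would be oxidised with Dess–Martin periodinane to (2S,4E,6E)-9-[4-(furan-3-ylmethyl)furan-3-yl]-2,6-dimethylnona-4,6-dienal F1. F1 would be homologated cold with dimethyl (1-diazo-2-oxopropyl)phosphonate and K2CO3 in MeOH (Seyferth–Gilbert homologation) to 3-[(3E,5E,8S)-4,8-dimethyldeca-3,5-dien-9-yn-1-yl]-4-(furan-3-ylmethyl)furan F2. Ester 22 would be saponified with LiOH to (2Z)-2-(hydroxymethyl)-3-iodoprop-2-enoic acid F3. F2 and F3 would then be joined with PdCl2(PPh3)2, CuI and Et3N in MeCN at rt. Sonogashira coupling should give (2Z,6S,8E,10E)-13-[4-(furan-3-ylmethyl)furan-3-yl]-2-(hydroxymethyl)-6,10-dimethyltrideca-2,8,10-trien-4-ynoic acid F4, which is not isolated. Its carboxylate should add 5-exo-dig and anti across the alkyne, giving the Z-alkylidene butenolide 31 directly. In this variant the lactone γ-carbon comes from the diazophosphonate and not from CO.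

2. Step 2. The difuryl cation may alkylate a second furan ring, or the furans may be degraded by acid before hydride is delivered. The fallback sets out from 1 and returns at 5, forming the ring–CH2–ring bond at the methylene oxidation level by cross-coupling. Commercial furan-3-ylmethanol would be converted with PBr3 in Et2O at 0 °C into 3-(bromomethyl)furan F5, used at once as a cold solution. Intermediate 3, made from 1 as in step 1, would be transmetalated with ZnCl2 to (4-bromofuran-3-yl)(chloro)zinc F6. Negishi coupling of F6 with F5 (Pd(PPh3)4, THF, 0 °C → rt) should give 5, since the benzylic-type C–Br bond adds to zerovalent palladium far faster than the ring C–Br bonds.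

3. Step 3. Lithium may move from C3 to an α-position of either furan or to the doubly activated CH2 by proton transfer before the oxetane is opened, or the Lewis acid may damage the furans. The fallback sets out from 5 and returns at 9, avoiding organolithium chemistry. Negishi coupling of 5 with commercial bromo[2-(1,3-dioxolan-2-yl)ethyl]zinc (Pd(OAc)2, SPhos, THF, 50 °C) should give 2-{2-[4-(furan-3-ylmethyl)furan-3-yl]ethyl}-1,3-dioxolane F7. Mild acetal hydrolysis (pyridinium p-toluenesulfonate, acetone/H2O, 50 °C) should then give aldehyde 9, which also makes the oxidation of step 4 unnecessary.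

Further compounds

F1 | step 12 | (2S,4E,6E)-9-[4-(furan-3-ylmethyl)furan-3-yl]-2,6-dimethylnona-4,6-dienal | O=C[C@@H](C)C/C=C/C(C)=C/CCc1cocc1Cc1ccoc1
F2 | step 12 | 3-[(3E,5E,8S)-4,8-dimethyldeca-3,5-dien-9-yn-1-yl]-4-(furan-3-ylmethyl)furan | C#C[C@@H](C)C/C=C/C(C)=C/CCc1cocc1Cc1ccoc1
F3 | step 12 | (2Z)-2-(hydroxymethyl)-3-iodoprop-2-enoic acid | OC(=O)/C(CO)=C\I
F4 | step 12 | (2Z,6S,8E,10E)-13-[4-(furan-3-ylmethyl)furan-3-yl]-2-(hydroxymethyl)-6,10-dimethyltrideca-2,8,10-trien-4-ynoic acid | OC(=O)/C(CO)=C\C#C[C@@H](C)C/C=C/C(C)=C/CCc1cocc1Cc1ccoc1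
F5 | step 2 | 3-(bromomethyl)furan | BrCc1ccoc1
F6 | step 2 | (4-bromofuran-3-yl)(chloro)zinc | Cl[Zn]c1cocc1Br
F7 | step 3 | 2-{2-[4-(furan-3-ylmethyl)furan-3-yl]ethyl}-1,3-dioxolane | C1COC(CCc2cocc2Cc2ccoc2)O1
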